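**Remark (one line):** locants C‑1 to C‑15 follow germacrane numbering of the target (carbocycle C‑1…C‑10, lactone carbonyl C‑12, methyls C‑13 and C‑14, hydroxymethyl C‑15); compounds 1, 3 and 6 and all reagents are taken as commercial.

## Retrosynthetic overview

1. Endgame: the target comes from protected germacradiene 25 by esterification of O‑8 with acid 28, oxidation of C‑12, acid‑induced ketal cleavage with spontaneous closure of the 6,12‑γ‑lactone (last ring), and desilylation.
2. Key disconnection: the ten‑membered carbocycle is opened across C‑2–C‑3 by an anionic oxy‑Cope transform to the cis‑1,2‑dialkenylcyclohexanol 21 (six‑membered ring C‑5…C‑10); the C‑14 methyl is traced back to the C‑10 oxygen through enol triflate 23.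
3. Enabling feature: the skipped 1,5‑diene C‑10=C‑1–C‑2–C‑3–C‑4=C‑5 of the cyclodecadiene, in which O‑6 and C‑15–O are cis on C‑4=C‑5 (so a seven‑membered ketal can bridge them and fix that alkene) and the methyl‑bearing C‑10 can start as a carbinol carbon.
4. Cyclohexanol 21 comes from vinyl epoxide 17: an O‑6‑tethered phosphonoacetate opens the epoxide at C‑5 (temporary cis‑fused α‑methylene lactone), which sets C‑5 and C‑10; the diene comes from enyne ring‑closing metathesis (first ring) and C‑6 from a Luche reduction.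
5. Enynone 13 comes from an Evans syn‑aldol of an imide of (S)‑4‑(PMB‑oxy)‑3‑methylbutanoic acid (from lactone 1, which also supplies the ester side chain) with butynal 7. Ring order: cyclohexene, cis‑lactone (temporary), dioxepane (temporary), ten‑membered ring, γ‑lactone.

Key step: step 16

## Route

Step 1
Reactants: 1 (S)-4-methyldihydrofuran-2(3H)-one
Product: 2 (S)-4-[(4-methoxybenzyl)oxy]-3-methylbutanoic acid
Conditions: KOH, 4-MeOC6H4CH2Cl, toluene, reflux; then KOH, MeOH/H2O; acidify to pH 4
Reagents that add atoms: 4-methoxybenzyl chloride COc1ccc(CCl)cc1; potassium hydroxide [K+].[OH-]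
Why: Alkaline opening of the γ‑lactone and Williamson etherification of the liberated primary alkoxide in one pot is the standard route to 4‑alkoxybutanoic acids; the C‑11 stereocentre (bought with 1) is not involved.

Step 2
Reactants: 2 (S)-4-[(4-methoxybenzyl)oxy]-3-methylbutanoic acid; 3 (R)-4-benzyloxazolidin-2-one
Product: 5 (R)-4-benzyl-3-{(S)-4-[(4-methoxybenzyl)oxy]-3-methylbutanoyl}oxazolidin-2-one, via mixed pivalic anhydride 4 (not isolated)
Conditions: t-BuCOCl, Et3N, THF, −20 °C; then 3, LiCl, 25 °C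
Reagents that add atoms: none
Why: Acylation of the LiCl‑activated oxazolidinone by the mixed pivalic anhydride (attack at the less hindered acyl carbon) is the routine preparation of Evans imides.

Step 3
Reactants: 6 4-(trimethylsilyl)but-3-yn-1-ol
Product: 7 4-(trimethylsilyl)but-3-ynal
Conditions: Dess–Martin periodinane, NaHCO3, CH2Cl2, 0 °C; used at once
Reagents that add atoms: none
Why: Dess–Martin oxidation under buffered, non‑basic conditions should give the β,γ‑alkynyl aldehyde without isomerization to the allenal.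

Step 4
Reactants: 5 (R)-4-benzyl-3-{(S)-4-[(4-methoxybenzyl)oxy]-3-methylbutanoyl}oxazolidin-2-one; 7 4-(trimethylsilyl)but-3-ynal
Product: 9 (R)-4-benzyl-3-{(2R,3S)-3-hydroxy-2-[(S)-1-((4-methoxybenzyl)oxy)propan-2-yl]-6-(trimethylsilyl)hex-5-ynoyl}oxazolidin-2-one, via boron enolate 8 (not isolated)
Conditions: Bu2BOTf, i-Pr2NEt, CH2Cl2, −78 → 0 °C; then 7, −78 °C; pH 7 buffer, MeOH, H2O2
Reagents that add atoms: none
Why: Evans syn‑aldol reaction: the (Z)‑boron enolate 8 reacts through a Zimmerman–Traxler chair in which the benzyl group of the auxiliary shields one enolate face, which sets C‑7 and C‑8 together (syn) under reagent control irrespective of C‑11.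

Step 5
Reactants: 9 Evans syn-aldol adduct
Product: 10 (2R,3S)-3-hydroxy-N-methoxy-N-methyl-2-[(S)-1-((4-methoxybenzyl)oxy)propan-2-yl]-6-(trimethylsilyl)hex-5-ynamide
Conditions: MeONHMe·HCl, AlMe3, CH2Cl2, −20 → 0 °C
Reagents that add atoms: N,O-dimethylhydroxylamine hydrochloride CNOC.Cl
Why: Aluminium amide transamidation of the aldol imide, assisted by chelation of the free β‑hydroxyl, should give the Weinreb amide and release the auxiliary without retro‑aldol cleavage.

Step 6
Reactants: 10 β-hydroxy Weinreb amide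
Product: 11 (2R,3S)-3-[(tert-butyldimethylsilyl)oxy]-N-methoxy-N-methyl-2-[(S)-1-((4-methoxybenzyl)oxy)propan-2-yl]-6-(trimethylsilyl)hex-5-ynamide
Conditions: t-BuMe2SiOTf, 2,6-lutidine, CH2Cl2, −78 °C
Reagents that add atoms: tert-butyldimethylsilyl triflate CC(C)(C)[Si](C)(C)OS(=O)(=O)C(F)(F)F
Why: Silylation of the secondary alcohol with the silyl triflate is fast at low temperature and gives an O‑8 protecting group that should survive every step up to step 18.

Step 7
Reactants: 11 silyl ether of the Weinreb amide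
Product: 12 (2R,3S)-3-[(tert-butyldimethylsilyl)oxy]-N-methoxy-N-methyl-2-[(S)-1-((4-methoxybenzyl)oxy)propan-2-yl]hex-5-ynamide
Conditions: K2CO3 (cat.), MeOH, 0 → 25 °C
Reagents that add atoms: none
Why: Base‑catalysed methanolysis cleaves only the alkynyl C–Si bond (the secondary silyl ether and the amide are inert) and frees the terminal alkyne needed for metathesis.

Step 8
Reactants: 12 terminal alkyne Weinreb amide
Product: 13 (4R,5S)-5-[(tert-butyldimethylsilyl)oxy]-4-[(S)-1-((4-methoxybenzyl)oxy)propan-2-yl]oct-1-en-7-yn-3-one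
Conditions: CH2=CHMgBr (3 equiv), THF, −78 → 0 °C; cold aq. citric acid quench
Reagents that add atoms: vinylmagnesium bromide C=C[Mg]Br
Why: Weinreb ketone synthesis: the magnesium chelate of the tetrahedral adduct stops at the ketone stage, and the acidic quench prevents conjugate addition of the liberated amine to the vinyl ketone.

Step 9
Reactants: 13 enynone
Product: 14 (5S,6R)-5-[(tert-butyldimethylsilyl)oxy]-6-[(S)-1-((4-methoxybenzyl)oxy)propan-2-yl]-3-vinylcyclohex-2-en-1-one
Conditions: second-generation Grubbs catalyst (5 mol%), C2H4 (1 atm), toluene, 60 °C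
Reagents that add atoms: none
Why: Ring‑closing enyne metathesis (exo mode) of the 1,7‑enyne should close the six‑membered ring C‑5…C‑10 and leave the vinyl group on C‑10, giving the conjugated dienone in one step.

Step 10
Reactants: 14 dienone
Product: 15 (1R,5S,6S)-5-[(tert-butyldimethylsilyl)oxy]-6-[(S)-1-((4-methoxybenzyl)oxy)propan-2-yl]-3-vinylcyclohex-2-en-1-ol (hydroxyl trans to the side chain and cis to the silyloxy group)
Conditions: NaBH4, CeCl3·7H2O, MeOH, −78 °C
Reagents that add atoms: none
Why: Luche reduction gives clean 1,2‑reduction with axial hydride delivery to the half‑chair that holds the C‑7 and C‑8 substituents equatorial, so the new C‑6 hydroxyl should be equatorial and trans to the C‑7 side chain.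

Step 11
Reactants: 15 dienol
Product: 16 anti-epoxy alcohol (5,10-epoxide of 15 on the face opposite to O-6; C-10 keeps the vinyl group)
Conditions: D-fructose-derived Shi ketone (30 mol%), KHSO5 (as Oxone), K2CO3, Bu4NHSO4, MeCN/CH2(OMe)2/aq. Na2B4O7 buffer, 0 °C
Reagents that add atoms: potassium peroxymonosulfate [K+].[O-]S(=O)(=O)OO
Why: Shi asymmetric epoxidation: the chiral dioxirane attacks the more electron‑rich trisubstituted ring alkene of the diene and, by analogy with 1‑substituted cyclohexenes (spiro transition state), should deliver oxygen to the face opposite to O‑6, which sets C‑5 and C‑10 under reagent control.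

Step 12
Reactants: 16 anti-epoxy alcohol
Product: 17 O-6 (diethoxyphosphoryl)acetate of 16
Conditions: (EtO)2P(O)CH2CO2H, DCC, DMAP (cat.), CH2Cl2, 0 °C
Reagents that add atoms: diethylphosphonoacetic acid CCOP(=O)(OCC)CC(=O)O
Why: Steglich esterification of the secondary alcohol under neutral conditions installs the carbon tether on O‑6 without opening the acid‑sensitive vinyl epoxide.

Step 13
Reactants: 17 epoxy phosphonoacetate
Product: 19 cis-fused α-methylene γ-lactone (C-15 carbonyl on O-6 and C-4 on C-5; tertiary C-10 hydroxyl trans to C-4; C-10 vinyl cis to C-4), via phosphono lactone 18 (not isolated)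
Conditions: NaH, THF, 0 → 40 °C; then (CH2O)n, 25 °C
Reagents that add atoms: formaldehyde C=O
Why: Proposed new method: deprotonation of the phosphonoacetate gives a stabilised carbanion that the O‑6 ester holds on the upper face, so it can reach only C‑5 anti to the epoxide C–O bond (5‑exo‑tet, trans‑diaxial opening by the Fürst–Plattner rule, inversion at C‑5), which delivers C‑4 cis to O‑6 and leaves the C‑10 oxygen trans to it, attack at the vinyl terminus being excluded by ring size; the tertiary alkoxide then re‑deprotonates α‑phosphono lactone 18, which undergoes Horner–Wadsworth–Emmons olefination with formaldehyde; the closest known reaction types are the intermolecular opening of epoxides by phosphonoacetate anions followed by formaldehyde olefination to α‑methylene γ‑lactones, and intramolecular epoxide openings by stabilised carbanions.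

Step 14
Reactants: 19 cis-fused α-methylene γ-lactone
Product: 20 triol (C-5 bears 3-hydroxyprop-1-en-2-yl; free hydroxyls at C-15 and C-6 and the tertiary C-10)
Conditions: (i-Bu)2AlH (5 equiv), CH2Cl2, −78 → 0 °C
Reagents that add atoms: none
Why: Excess (i‑Bu)2AlH reduces the lactone carbonyl twice (1,2‑reduction through the lactol) and should give the 2‑methylene‑1,4‑diol without touching the isolated alkenes or the ethers.

Step 15
Reactants: 20 triol
Product: 21 O-6,O-15-isopropylidene ketal of 20 (cis-fused 1,3-dioxepane; free tertiary C-10 hydroxyl; axial C-5 alkenyl and equatorial C-10 vinyl)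
Conditions: Me2C(OMe)2, PPTS (cat.), CH2Cl2, 0 °C
Reagents that add atoms: 2,2-dimethoxypropane COC(C)(C)OC
Why: Acid‑catalysed transketalization: only the C‑15 and C‑6 hydroxyls (axial C‑4, equatorial O‑6, gauche) can be bridged, as a seven‑membered 1,3‑dioxepane, whereas the tertiary C‑10 hydroxyl is anti‑periplanar to C‑4 and stays free.

Step 16
Reactants: 21 dioxepane-bridged cis-1,2-dialkenylcyclohexanol
Product: 23 ten-membered enol triflate (C-10 triflate trans to C-2; C-4=C-5 inside a 4,7-dihydro-1,3-dioxepine), via potassium enolate 22 (not isolated)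
Conditions: KN(SiMe3)2 (1.2 equiv), 18-crown-6, THF, −78 → 25 °C; then PhN(SO2CF3)2, −78 → 0 °C
Reagents that add atoms: N-phenylbis(trifluoromethanesulfonimide) O=S(=O)(N(c1ccccc1)S(=O)(=O)C(F)(F)F)C(F)(F)F
Why: Deprotonation of the tertiary C‑10 alcohol triggers an alkoxide‑accelerated [3,3] sigmatropic shift (anionic oxy‑Cope rearrangement) that breaks C‑5–C‑10 and forms C‑2–C‑3, and the regiodefined potassium enolate 22 is O‑sulfonylated in the same flask. The closest known reaction type is the anionic oxy‑Cope ring expansion of 1,2‑dialkenylcyclohexanols to cyclodec‑5‑enones with electrophilic trapping of the enolate. The ten‑membered ring is closed by a suprafacial six‑centre pericyclic ring expansion (six to ten atoms) and not by an end‑to‑end cyclization, so no high dilution is needed. No new sp3 stereocentre is formed; the stereocentres C‑5 and C‑10 are traded for the two trisubstituted alkenes: C‑4=C‑5 is fixed with C‑15 and C‑6 cis by the dioxepane ring, and C‑1=C‑10 by the chair transition state in which the equatorial vinyl group places O‑10 pseudo‑equatorial and C‑9 pseudo‑axial (C‑9 cis to C‑2). The step needs chair over boat selectivity and an enolate that does not equilibrate; the cyclohexane chair locked by the three equatorial groups at C‑6, C‑7 and C‑8 and the absence of any acidic C–H in 21 should secure both. The triflate then stands exactly where the C‑14 methyl is needed.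

Step 17
Reactants: 23 enol triflate
Product: 24 C-14 methyl germacradiene (8-O-silyl; 12-O-PMB; 6,15-O-isopropylidene)
Conditions: MeZnCl, Pd(PPh3)4 (5 mol%), THF, 25 °C
Reagents that add atoms: methylzinc chloride C[Zn]Cl
Why: Negishi cross‑coupling of the alkenyl triflate proceeds with retention of the C‑1=C‑10 geometry and replaces the former carbinol oxygen by the C‑14 methyl group.

Step 18
Reactants: 24 C-14 methyl germacradiene
Product: 25 C-8 alcohol
Conditions: Bu4NF, THF, 25 °C
Reagents that add atoms: none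
Why: Fluoride cleavage of the secondary silyl ether leaves the ketal, the PMB ether and the skipped diene untouched.

Step 19
Reactants: 1 (S)-4-methyldihydrofuran-2(3H)-one
Product: 26 sodium (S)-4-hydroxy-3-methylbutanoate
Conditions: NaOH (1 equiv), H2O/MeOH, 25 °C; evaporate
Reagents that add atoms: sodium hydroxide [Na+].[OH-]
Why: Saponification opens the lactone to the stable sodium hydroxy carboxylate, which is not acidified so that it cannot relactonize.

Step 20
Reactants: 26 sodium (S)-4-hydroxy-3-methylbutanoate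
Product: 28 (S)-4-[(tert-butyldiphenylsilyl)oxy]-3-methylbutanoic acid, via bis-silyl derivative 27 (not isolated)
Conditions: t-BuPh2SiCl (2.2 equiv), imidazole, DMF, 25 °C; then K2CO3 (cat.), MeOH/THF/H2O; pH 4
Reagents that add atoms: tert-butyl(chloro)diphenylsilane CC(C)(C)[Si](Cl)(c1ccccc1)c1ccccc1
Why: Silylation of both oxygens followed by selective mild solvolysis of the labile silyl ester is the usual route to ω‑silyloxy acids.

Step 21
Reactants: 25 C-8 alcohol; 28 (S)-4-[(tert-butyldiphenylsilyl)oxy]-3-methylbutanoic acid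
Product: 29 C-8 ester of 25 with acid 28
Conditions: DCC, DMAP, CH2Cl2, 25 °C
Reagents that add atoms: none
Why: Steglich esterification acylates the only free hydroxyl (C‑8) with the side‑chain acid, whose own hydroxyl is blocked so that it cannot lactonize.

Step 22
Reactants: 29 C-8 ester
Product: 30 C-12 primary alcohol
Conditions: DDQ, CH2Cl2/pH 7 buffer, 0 °C
Reagents that add atoms: none
Why: Oxidative cleavage of the PMB ether by DDQ in buffered wet CH2Cl2 frees the C‑12 alcohol; the isolated trisubstituted alkenes and the silyl ether should be inert.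

Step 23
Reactants: 30 C-12 primary alcohol
Product: 31 C-12 carboxylic acid
Conditions: TEMPO (cat.), PhI(OAc)2, MeCN/H2O, NaHCO3, 0 → 25 °C
Reagents that add atoms: water O
Why: TEMPO/PhI(OAc)2 oxidation in aqueous MeCN takes the only free (primary) alcohol through the aldehyde hydrate to the acid without epimerizing C‑11 or touching the alkenes.

Step 24
Reactants: 31 C-12 carboxylic acid
Product: 33 O-silyl target (6,12-γ-lactone closed; C-15 hydroxyl free; side-chain hydroxyl as tert-butyldiphenylsilyl ether), via hydroxy acid 32 (not isolated)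
Conditions: AcOH/THF/H2O (3:1:1), 25 °C
Reagents that add atoms: none
Why: Mild aqueous acid hydrolyses the seven‑membered ketal and the liberated 6‑hydroxy 12‑acid should close spontaneously to the γ‑lactone; the trans ring fusion and the C‑11 methyl configuration follow from C‑6, C‑7 and C‑11 already in place.

Step 25
Reactants: 33 O-silyl target
Product: 34 CNP0160815.1
Conditions: HF·pyridine, pyridine, THF, 0 → 25 °C
Reagents that add atoms: none
Why: Buffered HF·pyridine removes the primary silyl ether under conditions mild enough to keep the 4‑hydroxy ester side chain from lactonizing.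

## Compound list

1 | (S)-4-methyldihydrofuran-2(3H)-one | O=C1C[C@H](C)CO1 | starting material
2 | (S)-4-[(4-methoxybenzyl)oxy]-3-methylbutanoic acid | OC(=O)C[C@H](C)COCc1ccc(OC)cc1 | intermediate
3 | (R)-4-benzyloxazolidin-2-one | O=C1N[C@H](Cc2ccccc2)CO1 | starting material
4 | mixed anhydride of 2 with pivalic acid | CC(C)(C)C(=O)OC(=O)C[C@H](C)COCc1ccc(OC)cc1 | intermediate (not isolated)
5 | (R)-4-benzyl-3-{(S)-4-[(4-methoxybenzyl)oxy]-3-methylbutanoyl}oxazolidin-2-one | O=C(C[C@H](C)COCc1ccc(OC)cc1)N1[C@H](Cc2ccccc2)COC1=O | intermediate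
6 | 4-(trimethylsilyl)but-3-yn-1-ol | C[Si](C)(C)C#CCCO | starting material
7 | 4-(trimethylsilyl)but-3-ynal | C[Si](C)(C)C#CCC=O | intermediate
8 | (Z)-dibutylboron enolate of 5 | CCCCB(CCCC)O/C(=C\[C@H](C)COCc1ccc(OC)cc1)N1[C@H](Cc2ccccc2)COC1=O | intermediate (not isolated)
9 | (R)-4-benzyl-3-{(2R,3S)-3-hydroxy-2-[(S)-1-((4-methoxybenzyl)oxy)propan-2-yl]-6-(trimethylsilyl)hex-5-ynoyl}oxazolidin-2-one | O=C(N1[C@H](Cc2ccccc2)COC1=O)[C@H]([C@H](C)COCc1ccc(OC)cc1)[C@@H](O)CC#C[Si](C)(C)C | intermediate
10 | (2R,3S)-3-hydroxy-N-methoxy-N-methyl-2-[(S)-1-((4-methoxybenzyl)oxy)propan-2-yl]-6-(trimethylsilyl)hex-5-ynamide | CON(C)C(=O)[C@H]([C@H](C)COCc1ccc(OC)cc1)[C@@H](O)CC#C[Si](C)(C)C | intermediate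
11 | (2R,3S)-3-[(tert-butyldimethylsilyl)oxy]-N-methoxy-N-methyl-2-[(S)-1-((4-methoxybenzyl)oxy)propan-2-yl]-6-(trimethylsilyl)hex-5-ynamide | CON(C)C(=O)[C@H]([C@H](C)COCc1ccc(OC)cc1)[C@@H](O[Si](C)(C)C(C)(C)C)CC#C[Si](C)(C)C | intermediate
12 | (2R,3S)-3-[(tert-butyldimethylsilyl)oxy]-N-methoxy-N-methyl-2-[(S)-1-((4-methoxybenzyl)oxy)propan-2-yl]hex-5-ynamide | CON(C)C(=O)[C@H]([C@H](C)COCc1ccc(OC)cc1)[C@@H](O[Si](C)(C)C(C)(C)C)CC#C | intermediate
13 | (4R,5S)-5-[(tert-butyldimethylsilyl)oxy]-4-[(S)-1-((4-methoxybenzyl)oxy)propan-2-yl]oct-1-en-7-yn-3-one | C=CC(=O)[C@H]([C@H](C)COCc1ccc(OC)cc1)[C@@H](O[Si](C)(C)C(C)(C)C)CC#C | intermediate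
14 | (5S,6R)-5-[(tert-butyldimethylsilyl)oxy]-6-[(S)-1-((4-methoxybenzyl)oxy)propan-2-yl]-3-vinylcyclohex-2-en-1-one | O=C1C=C(C=C)C[C@H](O[Si](C)(C)C(C)(C)C)[C@H]1[C@H](C)COCc1ccc(OC)cc1 | intermediate
15 | (1R,5S,6S)-5-[(tert-butyldimethylsilyl)oxy]-6-[(S)-1-((4-methoxybenzyl)oxy)propan-2-yl]-3-vinylcyclohex-2-en-1-ol | O[C@@H]1C=C(C=C)C[C@H](O[Si](C)(C)C(C)(C)C)[C@H]1[C@H](C)COCc1ccc(OC)cc1 | intermediate
16 | anti-epoxy alcohol (5,10-epoxide opposite to O-6; C-10 vinyl) | O[C@@H]1[C@H]2O[C@@]2(C=C)C[C@H](O[Si](C)(C)C(C)(C)C)[C@H]1[C@H](C)COCc1ccc(OC)cc1 | intermediate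
17 | O-6 (diethoxyphosphoryl)acetate of 16 | CCOP(=O)(OCC)CC(=O)O[C@@H]1[C@H]2O[C@@]2(C=C)C[C@H](O[Si](C)(C)C(C)(C)C)[C@H]1[C@H](C)COCc1ccc(OC)cc1 | intermediate
18 | cis-fused α-(diethoxyphosphoryl) γ-lactone with tertiary C-10 alcohol (C-4 epimers) | CCOP(=O)(OCC)C1C(=O)O[C@@H]2[C@H]1[C@](O)(C=C)C[C@H](O[Si](C)(C)C(C)(C)C)[C@H]2[C@H](C)COCc1ccc(OC)cc1 | intermediate (not isolated)
19 | cis-fused α-methylene γ-lactone with tertiary C-10 alcohol (OH trans to C-4; vinyl cis to C-4) | C=C1C(=O)O[C@@H]2[C@H]1[C@](O)(C=C)C[C@H](O[Si](C)(C)C(C)(C)C)[C@H]2[C@H](C)COCc1ccc(OC)cc1 | intermediate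
20 | triol (C-5 3-hydroxyprop-1-en-2-yl; 6-OH; tertiary 10-OH) | C=C(CO)[C@H]1[C@@H](O)[C@H]([C@H](C)COCc2ccc(OC)cc2)[C@@H](O[Si](C)(C)C(C)(C)C)C[C@@]1(O)C=C | intermediate
21 | O-6,O-15-isopropylidene ketal of 20 (cis-fused 1,3-dioxepane; free tertiary 10-OH) | C=C1COC(C)(C)O[C@@H]2[C@H]1[C@](O)(C=C)C[C@H](O[Si](C)(C)C(C)(C)C)[C@H]2[C@H](C)COCc1ccc(OC)cc1 | intermediate
22 | potassium enolate of the ring-expanded ketone (C-1=C-10 ring-cis) | [K+].[O-]/C1=C/CC/C2=C/[C@@H](OC(C)(C)OC2)[C@H]([C@H](C)COCc3ccc(OC)cc3)[C@@H](O[Si](C)(C)C(C)(C)C)C1 | intermediate (not isolated)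
23 | ten-membered enol triflate (triflate on C-10 trans to C-2) | FC(F)(F)S(=O)(=O)O/C1=C/CC/C2=C/[C@@H](OC(C)(C)OC2)[C@H]([C@H](C)COCc3ccc(OC)cc3)[C@@H](O[Si](C)(C)C(C)(C)C)C1 | intermediate
24 | C-14 methyl germacradiene (8-O-silyl; 12-O-PMB; 6,15-O-isopropylidene) | C/C1=C/CC/C2=C/[C@@H](OC(C)(C)OC2)[C@H]([C@H](C)COCc3ccc(OC)cc3)[C@@H](O[Si](C)(C)C(C)(C)C)C1 | intermediate
25 | C-8 alcohol | C/C1=C/CC/C2=C/[C@@H](OC(C)(C)OC2)[C@H]([C@H](C)COCc3ccc(OC)cc3)[C@@H](O)C1 | intermediate
26 | sodium (S)-4-hydroxy-3-methylbutanoate | [Na+].[O-]C(=O)C[C@H](C)CO | intermediate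
27 | tert-butyldiphenylsilyl (S)-4-[(tert-butyldiphenylsilyl)oxy]-3-methylbutanoate | CC(C)(C)[Si](OC(=O)C[C@H](C)CO[Si](c1ccccc1)(c1ccccc1)C(C)(C)C)(c1ccccc1)c1ccccc1 | intermediate (not isolated)
28 | (S)-4-[(tert-butyldiphenylsilyl)oxy]-3-methylbutanoic acid | OC(=O)C[C@H](C)CO[Si](c1ccccc1)(c1ccccc1)C(C)(C)C | intermediate
29 | C-8 ester of 25 with 28 | C/C1=C/CC/C2=C/[C@@H](OC(C)(C)OC2)[C@H]([C@H](C)COCc3ccc(OC)cc3)[C@@H](OC(=O)C[C@H](C)CO[Si](c3ccccc3)(c3ccccc3)C(C)(C)C)C1 | intermediate
30 | C-12 primary alcohol | C/C1=C/CC/C2=C/[C@@H](OC(C)(C)OC2)[C@H]([C@H](C)CO)[C@@H](OC(=O)C[C@H](C)CO[Si](c3ccccc3)(c3ccccc3)C(C)(C)C)C1 | intermediate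
31 | C-12 carboxylic acid | C/C1=C/CC/C2=C/[C@@H](OC(C)(C)OC2)[C@H]([C@H](C)C(=O)O)[C@@H](OC(=O)C[C@H](C)CO[Si](c3ccccc3)(c3ccccc3)C(C)(C)C)C1 | intermediate
32 | 6,15-dihydroxy 12-acid | C/C1=C/CC/C(CO)=C/[C@@H](O)[C@H]([C@H](C)C(=O)O)[C@@H](OC(=O)C[C@H](C)CO[Si](c2ccccc2)(c2ccccc2)C(C)(C)C)C1 | intermediate (not isolated)
33 | O-silyl target (side-chain tert-butyldiphenylsilyl ether) | C/C1=C/CC/C(CO)=C/[C@H]2OC(=O)[C@@H](C)[C@@H]2[C@@H](OC(=O)C[C@H](C)CO[Si](c3ccccc3)(c3ccccc3)C(C)(C)C)C1 | intermediate
34 | CNP0160815.1 | C/C1=C/CC/C(CO)=C/[C@H]2OC(=O)[C@@H](C)[C@@H]2[C@@H](OC(=O)C[C@H](C)CO)C1 | target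

## Step count and risks

Total step count: 25. Longest linear sequence: 22 steps (steps 1, 2, 4–18 and 21–25, from lactone 1).

**Step 13 (Proposed new method).** The ester tether has to leave its preferred s‑trans conformation before the carbanion can line up behind C‑5, so base‑induced elimination of the vinyl epoxide or intermolecular alkylation may outrun ring closure. The fallback uses known chemistry only and sets out from epoxy alcohol 16. O‑6 is capped (Et3SiCl, imidazole, CH2Cl2) to give the triethylsilyl ether F1, which blocks epoxide migration under base. LiC≡CH·H2NCH2CH2NH2 in DMSO then opens the epoxide at the secondary C‑5 (trans‑diaxial; the tertiary C‑10 is not attacked) to give the C‑5 ethynyl C‑10 carbinol F2. PPTS in MeOH frees O‑6 to give the alkynediol F3. Palladium‑catalysed cyclocarbonylation of this cis‑homopropargylic alcohol (PdCl2, PPh3, SnCl2, CO, MeCN, 70 °C) builds the α‑methylene lactone and comes back to the route at 19.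

**Step 16 (key step).** Proton transfer to the potassium enolate (from unreacted carbinol during a slow rearrangement) may scramble the enolate before it is sulfonylated, or the sigmatropic shift may stall at temperatures the enolate tolerates. The fallback sets out from 21, which is silylated (Me3SiOTf, 2,6‑lutidine, CH2Cl2, −78 °C) to the trimethylsilyl ether F4. A neutral thermal siloxy‑Cope rearrangement (degassed decalin, sealed tube, about 200 °C) through the same chair should give the isolable silyl enol ether F5. Regiospecific cleavage with MeLi (THF, 0 °C) to the lithium enolate and sulfonylation with PhN(SO2CF3)2 comes back to the route at 23.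

**Step 11.** Facial selectivity may be poor, the vinyl group may be epoxidised as well, or the tertiary allylic epoxide may be opened solvolytically in the aqueous buffer. The fallback sets out from dienone 14 and uses substrate direction instead of reagent control. LiBH(s‑Bu)3 (THF, −78 °C; equatorial attack) gives the C‑6 epimeric dienol F6. Hydroxyl‑directed epoxidation (VO(acac)2, t‑BuOOH, CH2Cl2) delivers oxygen syn to that hydroxyl, to the same lower face, giving the syn‑epoxy alcohol F7. Mitsunobu esterification with diethylphosphonoacetic acid (PPh3, DIAD, THF) inverts C‑6 and comes back to the route at 17.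

## Further compounds

F1 | step 13 | O-6 triethylsilyl ether of epoxy alcohol 16 | CC[Si](CC)(CC)O[C@@H]1[C@H]2O[C@@]2(C=C)C[C@H](O[Si](C)(C)C(C)(C)C)[C@H]1[C@H](C)COCc1ccc(OC)cc1
F2 | step 13 | C-5 ethynyl C-10 carbinol (O-6 triethylsilyl ether) | C#C[C@H]1[C@@H](O[Si](CC)(CC)CC)[C@H]([C@H](C)COCc2ccc(OC)cc2)[C@@H](O[Si](C)(C)C(C)(C)C)C[C@@]1(O)C=C
F3 | step 13 | alkynediol (C-5 ethynyl cis to the free 6-OH; tertiary 10-OH) | C#C[C@H]1[C@@H](O)[C@H]([C@H](C)COCc2ccc(OC)cc2)[C@@H](O[Si](C)(C)C(C)(C)C)C[C@@]1(O)C=C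
F4 | step 16 | C-10 trimethylsilyl ether of 21 | C=C1COC(C)(C)O[C@@H]2[C@H]1[C@](O[Si](C)(C)C)(C=C)C[C@H](O[Si](C)(C)C(C)(C)C)[C@H]2[C@H](C)COCc1ccc(OC)cc1
F5 | step 16 | ten-membered trimethylsilyl enol ether (silyloxy on C-10 trans to C-2) | C[Si](C)(C)O/C1=C/CC/C2=C/[C@@H](OC(C)(C)OC2)[C@H]([C@H](C)COCc3ccc(OC)cc3)[C@@H](O[Si](C)(C)C(C)(C)C)C1
F6 | step 11 | C-6 epimer of dienol 15 (hydroxyl cis to the C-7 side chain) | O[C@H]1C=C(C=C)C[C@H](O[Si](C)(C)C(C)(C)C)[C@H]1[C@H](C)COCc1ccc(OC)cc1
F7 | step 11 | syn-epoxy alcohol (5,10-epoxide on the same face as the C-6 hydroxyl) | O[C@H]1[C@H]2O[C@@]2(C=C)C[C@H](O[Si](C)(C)C(C)(C)C)[C@H]1[C@H](C)COCc1ccc(OC)cc1
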